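The numbers in the tables are simulated with constants of no real substance; the scatter is artificial.

0.830 is the figure I work from: the target I expect in the flask over the target the noon run made, both at 6.00 min.

common to all: gas 88 mM (held)
- dawn: starting material 1 M; second substrate 1.5 M; free catalyst 3 mM; run made earlier
- midnight: starting material 2.2 M; second substrate 1.5 M; free catalyst 3 mM; run made earlier
- noon: starting material 1.5 M; second substrate 0.75 M; free catalyst 3 mM; run made earlier
- flask: starting material 1.5 M; second substrate 1.50 M; free catalyst 3.0 mM

| run | time / min | target / % |
|---|---|---|
| dawn | 0.333 | 0 |
| dawn | 1.00 | 3 |
| dawn | 1.50 | 6 |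
| dawn | 2.50 | 7 |
| dawn | 4.00 | 16 |
| dawn | 5.00 | 18 |
| dawn | 6.00 | 22 |
| midnight | 0.833 | 2 |
| midnight | 1.50 | 3 |
| midnight | 2.50 | 7 |
| midnight | 3.00 | 7 |
| midnight | 4.00 | 9 |
| midnight | 5.00 | 13 |
| midnight | 6.00 | 14 |
| noon | 0.500 | 0 |
| noon | 0.833 | 5 |
| noon | 1.50 | 4 |
| noon | 3.00 | 9 |
| noon | 6.00 | 21 |

(each reading ± 1.5 percentage points)

- at the start none of partner is dissolved
- the numbers in the tables scatter by 1.5 percentage points (one standard deviation)
- steps thought possible: partner + catalyst intermediate B -> free catalyst + second product; gas <-> partner; starting material + free catalyst <-> catalyst intermediate A; second substrate + free catalyst <-> catalyst intermediate B; partner + catalyst intermediate A -> free catalyst + target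
- no earlier run changes the charge of free catalyst; that part of a forecast is a guess

1. apparent order in second substrate when 5.0 % of the starting material are converted (percent change of the rate of making target for one percent more second substrate charged)
2. apparent order in free catalyst when 5.0 % of the starting material are converted (percent change of the rate of making target for one percent more free catalyst charged)
3. factor on the rate of making target when 5.0 % of the starting material are converted if free catalyst is charged twice over

- I call this figure the second-substrate ratio: target at full second substrate over target at the lower charge, with starting material equal and one time for both, so time drops out.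
- The first amount is a reading: the noon run, with 0.75 M of second substrate, has made 0.315 M of target at 6.00 min.
- The second amount I reckon. The dawn run has made 0.220 M and the midnight run 0.308 M at that time, both with the flask's second substrate, so the power of starting material between them is 0.427. This puts the flask, at 1.5 M, at 0.262 M.
- The noon run has half the flask's second substrate, so the logarithm of the ratio over the logarithm of that charge ratio gives my apparent order, −0.268. It comes from totals, not from the rate at 5.0 % conversion, and each reading scatters by 1.5 percentage points.
- The forecast says −0.35 for the order in second substrate, which differs from my figure. For free catalyst it guesses an order of 0.6 and a factor 1.5, and of a rate limited by chemistry or by gas transfer it says that "these runs cannot separate the two cases".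

    partner + catalyst intermediate B → free catalyst + second product (k = 2310 M⁻¹ min⁻¹)
    gas ⇌ partner, rate k2*(csat - [partner]) (kL = 2.77 min⁻¹)
    starting material + free catalyst ⇌ catalyst intermediate A (K = 1.82 M⁻¹, k = 2270 M⁻¹ min⁻¹)
    second substrate + free catalyst ⇌ catalyst intermediate B (K = 1.10 M⁻¹, k = 60.1 M⁻¹ min⁻¹)
    partner + catalyst intermediate A → free catalyst + target (k = 479 M⁻¹ min⁻¹)

- The flask gives an order of −0.28 in second substrate, an order of 0.54 in free catalyst and a factor 1.34. At 5.00 min, catalyst intermediate B holds 11.6 % of the flask's catalyst and catalyst intermediate A 61.3 %. Turned round, the second-substrate ratio, reckoned at 6.00 min, carries the flask's 15.5 % of target at 5.00 min over to the noon run as 18.7 %, and the noon run reads 9 % at 3.00 min and 21 % at 6.00 min.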